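A flat top in a target curve is easily taken for a flask that has stopped.

| setting | alpha | flask |
|---|---|---|
| starting material | 0.50 mM | 0.50 mM |
| partner | 0.50 mM | 0.500 mM |
| protic impurity | 0.010 mM | 0.0100 mM |
| free catalyst | 0.75 µM | 0.75 µM |
| remark | the very flask that is asked about, followed so far |  |
| time |  | 12 min |

In this flask starting material and partner stand at equal charges. My own reckoning takes one of each for every target formed. The ceiling, 100% here, is the smaller charge as a fraction of the starting material charged, the share allowed by the limiting reagent.

alpha run (percent of the starting material charged)

| time / min | target / % |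
|---|---|
| 0.667 | 37.6 |
| 1.00 | 48.5 |
| 1.50 | 59.6 |
| 2.50 | 64.4 |
| 4.00 | 63.7 |

(scatter of a reading: 1 percentage point)



Alpha is this same flask, followed so far. Its readings climb to 64.4% at 2.50 min, then show 63.7% at 4.00 min, a drop of 0.7 percentage points against a scatter of 1 point. So the top reading lies 36 points under the ceiling, but target readings do not show where that share stands.

* the moment within 12 min at which there is most target
* the amount of target, in percent of the starting material charged, at that time

The forecast puts the maximum at 2.8 min, within 2 min to 4.5 min, with 65%, within 63.5% to 66.5%. It adds: “Any later change should be a slow decline”.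

The flask gives its most target at 2.70 min, namely 65.6%, so both values lie inside the forecast's ranges.

    starting material + free catalyst ⇌ catalyst intermediate A (K = 1470 L mol⁻¹, k = 7.10 × 10⁵ L mol⁻¹ s⁻¹)
    starting material + protic impurity → quenched substrate (k = 15100 L mol⁻¹ s⁻¹)
    partner + catalyst intermediate A ⇌ catalyst intermediate B (K = 4700 L mol⁻¹, k = 3.18 × 10⁵ L mol⁻¹ s⁻¹)
    catalyst intermediate C → free catalyst + target (k = 157 s⁻¹)
    catalyst intermediate B → catalyst intermediate C (k = 20.3 s⁻¹)
    target + free catalyst ⇌ isomer of the product + free catalyst, rate k6*[free catalyst]*[target] forward; the back reaction follows from the equilibrium constant (K = 1.93, k = 3510 L mol⁻¹ s⁻¹)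

At 2.70 min this flask holds target 65.6% and isomer of the product 13.7%, together 79.3% against the ceiling of 100%, with starting material still at 18.7%. The top is therefore no stop: by 12.0 min target has fallen to 39.7% and the isomer has risen to 55.4%. The neighbour flask with 0.20 mM of partner has a ceiling of 40.0%. Its target peaks at 31.4%. At 12.0 min that flask has partner at 0% and starting material at 58.0%, while its target 18.0% and isomer of the product 22.0% come to 40.0%.

(The data come from a simulation on assumed constants, noise included.)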